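**Plan**
1. Ring numbering used throughout: C1 carries the acyl chain, C2 the 3,4-dimethoxyphenyl group, C3=C4 is the ring alkene, C5 is CH2, C6 carries the 4-hydroxy-3-methoxyphenyl group.
2. Retrosynthesis: the two phenols are masked as acetates, then the cyclohexene is opened by a retro-[4+2] across C1–C2 and C5–C6 (the C3=C4 alkene with the acyl group on C1 is the Diels–Alder retron). This gives curcumin diacetate as dienophile and (E)-1-(3,4-dimethoxyphenyl)buta-1,3-diene as diene; the diene is cut at its terminal C=C to 3,4-dimethoxycinnamaldehyde.
3. Forward: Wittig methylenation gives the diene and curcumin is diacetylated. The enolized 1,3-diketone (O=C–CH=C–OH, next to the future C1) then binds a chiral diol borate as a cationic six-membered O–B–O chelate ring, and one exo Diels–Alder reaction on one of the two equivalent enone arms builds the cyclohexene, the only new ring. Deacetylation ends the route; the dienone chain comes ready-made from curcumin.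
4. Stereochemistry: C1/C6 trans from the E enone, C1/C2 trans from the exo transition state of the E diene, absolute configuration (1R,2R,6S) from the ligand on boron; no centre is touched afterwards.

Key step: step 3

Assumption: the enantiomer of the ligand that delivers the (1R,2R,6S)-cycloadduct is fixed in a test run (both are equally available), and the diketone is drawn throughout as the keto–enol tautomer of the target SMILES.

**Step 1**
Reactants: 1 (E)-3-(3,4-dimethoxyphenyl)prop-2-enal
Product: 2 (E)-1-(3,4-dimethoxyphenyl)buta-1,3-diene
Conditions: MePPh3Br, KOtBu, THF, 0 °C to rt; product kept cold over BHT and used fresh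
Reagents that add atoms: methyltriphenylphosphonium bromide, C[P+](c1ccccc1)(c1ccccc1)c1ccccc1.[Br-]
Why: Wittig methylenation, in which the non-stabilized ylide adds only to the aldehyde carbon, the existing E styryl bond is untouched and the new terminal alkene carries no stereochemistry.

**Step 2**
Reactants: 3 curcumin
Product: 4 di-O-acetylcurcumin
Conditions: Ac2O (2.2 equiv), pyridine, CH2Cl2, 0 °C to rt
Reagents that add atoms: acetic anhydride, CC(=O)OC(C)=O
Why: Acylation of phenols with an anhydride under pyridine catalysis, in which the two phenols are far more nucleophilic than the hydrogen-bonded enol and the small excess of Ac2O should leave the enol free; no stereocenter is involved.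

**Step 3**
Reactants: 4 di-O-acetylcurcumin (two-fold excess over 2); 2 (E)-1-(3,4-dimethoxyphenyl)buta-1,3-diene
Product: 7 (1R,2R,6S)-cycloadduct diacetate (acyl group on C1 trans to both aryl groups), via dienophile spiroborate 5 (not isolated), via cycloadduct spiroborate 6 (not isolated)
Conditions: B(OPh)3 and the appropriate enantiomer of VANOL [3,3'-diphenyl-2,2'-binaphthalene-1,1'-diol] premixed (1 equiv each per 4), 4 Å molecular sieves, PhCF3, 40 °C, then 4; then 2, rt; then THF, 1 M aq HCl, rt
Reagents that add atoms: none
Why: Proposed new method: triphenyl borate, the diol and the enol of 4 should exchange to the twofold-symmetric spiroborate 5, whose six-membered O–B–O diketonate chelate carries the positive charge and lowers the LUMO of both s-cis enone arms, so that diene 2 adds to one arm in a concerted, asynchronous normal-demand [4+2] cycloaddition (CH2 terminus to the β-carbon, aryl-bearing terminus to the α-carbon) and acid hydrolysis of chelate 6 frees 7 and the ligand. The closest known reaction type is the asymmetric Diels–Alder reaction of 2'-hydroxychalcones with 1-aryl dienes promoted by borates of chiral biaryl diols, in which an o-acylphenolate and not a 1,3-diketonate forms the chelate. The cyclohexene is closed intermolecularly in a suprafacial–suprafacial [4πs+2πs] mode, both new σ bonds forming on one face of the enone. C1 and C6 should come out trans because the E geometry of the enone is kept, C2 should come out trans to C1 through the exo transition state (carbonyl exo, β-aryl endo), in which the dimethoxyphenyl ring of the E diene can stack on the electron-poor chelate ring, and the absolute configuration (1R,2R,6S) follows from addition to the Si face of the α- and β-carbons, the Re face of each arm lying under a vaulted naphthalene of the chosen ligand enantiomer. The step needs ortho regioselectivity (secured by the polarized chelated enone and the 1-aryl diene), exo and facial selectivity (expected from the ligand) and mono-addition; the two arms are equivalent by symmetry, so either gives the same product, and the two-fold excess of 4 should keep the second arm from reacting, with unreacted 4 and the ligand recovered.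

**Step 4**
Reactants: 7 (1R,2R,6S)-cycloadduct diacetate
Product: 8 target, (2Z,4E)-1-[(1R,2R,6S)-2-(3,4-dimethoxyphenyl)-6-(4-hydroxy-3-methoxyphenyl)cyclohex-3-en-1-yl]-3-hydroxy-5-(4-hydroxy-3-methoxyphenyl)penta-2,4-dien-1-one
Conditions: K2CO3, degassed MeOH/THF, 0 °C, argon; then aq NaH2PO4
Reagents that add atoms: none
Why: Base-catalysed transesterification of aryl acetates (Zemplén-type methanolysis), in which the aryl esters should cleave quickly at 0 °C while the diketone sits as its potassium enolate, which blocks a second deprotonation at ring C1, and the all-trans arrangement is in any case the thermodynamically preferred one, so the three stereocenters should be kept.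

**Compound list**
1 | (E)-3-(3,4-dimethoxyphenyl)prop-2-enal (3,4-dimethoxycinnamaldehyde) | COc1ccc(/C=C/C=O)cc1OC | starting material
2 | (E)-1-(3,4-dimethoxyphenyl)buta-1,3-diene | COc1ccc(/C=C/C=C)cc1OC | intermediate
3 | curcumin, (1E,4Z,6E)-5-hydroxy-1,7-bis(4-hydroxy-3-methoxyphenyl)hepta-1,4,6-trien-3-one | COc1cc(/C=C/C(O)=C/C(=O)/C=C/c2ccc(O)c(OC)c2)ccc1O | starting material
4 | di-O-acetylcurcumin (both phenols as acetates) | COc1cc(/C=C/C(O)=C/C(=O)/C=C/c2ccc(OC(C)=O)c(OC)c2)ccc1OC(C)=O | intermediate
5 | dienophile spiroborate: boron bound to the diketonate of 4 and to the VANOL diolate (axial configuration not expressible in plain SMILES) | CC(=O)Oc1ccc(/C=C/C2=CC(/C=C/c3ccc(OC(C)=O)c(OC)c3)=[O+][B-]3(O2)Oc2c(-c4c(O3)c5ccccc5cc4-c4ccccc4)c(-c4ccccc4)cc4ccccc24)cc1OC | intermediate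
6 | cycloadduct spiroborate: boron bound to the diketonate of 7 and to the VANOL diolate | CC(=O)Oc1ccc(/C=C/C2=CC([C@@H]3[C@@H](c4ccc(OC(C)=O)c(OC)c4)CC=C[C@H]3c3ccc(OC)c(OC)c3)=[O+][B-]3(O2)Oc2c(-c4c(O3)c5ccccc5cc4-c4ccccc4)c(-c4ccccc4)cc4ccccc24)cc1OC | intermediate
7 | 4-[(1E,3Z)-5-[(1R,2R,6S)-6-(4-acetoxy-3-methoxyphenyl)-2-(3,4-dimethoxyphenyl)cyclohex-3-en-1-yl]-3-hydroxy-5-oxopenta-1,3-dien-1-yl]-2-methoxyphenyl acetate | COc1cc(/C=C/C(O)=C/C(=O)[C@@H]2[C@@H](c3ccc(OC(C)=O)c(OC)c3)CC=C[C@H]2c2ccc(OC)c(OC)c2)ccc1OC(C)=O | intermediate
8 | (2Z,4E)-1-[(1R,2R,6S)-2-(3,4-dimethoxyphenyl)-6-(4-hydroxy-3-methoxyphenyl)cyclohex-3-en-1-yl]-3-hydroxy-5-(4-hydroxy-3-methoxyphenyl)penta-2,4-dien-1-one | COc1cc(/C=C/C(O)=C/C(=O)[C@@H]2[C@@H](c3ccc(O)c(OC)c3)CC=C[C@H]2c2ccc(OC)c(OC)c2)ccc1O | target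

**Count**
Total steps: 4. Longest linear sequence: 3 steps (3 → 4 → 7 → 8, or 1 → 2 → 7 → 8).

**Steps most likely to fail**

1. Step 3 (proposed new method). What may go wrong: too little discrimination between exo and endo modes or between the two faces, over-addition to the second enone arm, acid-induced oligomerization of the electron-rich diene, or incomplete release of boron. The fallback uses known chemistry, sets out from 4 (with 2) and comes back at 7. Excess 4 and 2 would be heated without boron or ligand (toluene, 150 °C, sealed tube, BHT). The thermal Diels–Alder reaction of a chalcone-type enone with a 1-aryl diene should give the exo cycloadduct as a racemate, that is 7 together with its enantiomer, the (1S,2S,6R)-cycloadduct diacetate F1. After chromatographic removal of endo-mode material, the racemate would be resolved by preparative HPLC on a chiral stationary phase (amylose tris(3,5-dimethylphenylcarbamate)), and 7 would go on into step 4.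

2. Step 4. What may go wrong: base-induced degradation of the enolized dienone chain (retro-Claisen cleavage, autoxidation of the phenoxide and enolate) during methanolysis. The fallback changes the protecting group so that the end step is a fluoride cleavage; it sets out from 3 and comes back at 8. Curcumin would be silylated (TBSCl, imidazole, DMF) to bis(tert-butyldimethylsilyl)curcumin F2. The conditions of step 3 would take it through the silyl dienophile spiroborate F3 and the silyl cycloadduct spiroborate F4 to the bis(tert-butyldimethylsilyl) cycloadduct F5. HF·pyridine in THF/pyridine at 0 °C, under which the enolized diketone is stable, would then give 8.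

3. Step 1. What may go wrong: [4+2] dimerization or polymerization of the electron-rich diene during removal of triphenylphosphine oxide and on storage. The fallback is a two-stage Peterson olefination that keeps a storable precursor; it sets out from 1 and comes back at 2. Me3SiCH2MgCl would add to the aldehyde (THF, −78 °C) to give racemic (E)-4-(3,4-dimethoxyphenyl)-1-(trimethylsilyl)but-3-en-2-ol F6. KH (THF, 0 °C) would then bring about the syn-elimination just before step 3, so that 2 is never stored.

**Further compounds**
F1 | step 3 | (1S,2S,6R)-cycloadduct diacetate, enantiomer of 7 | COc1cc(/C=C/C(O)=C/C(=O)[C@H]2[C@H](c3ccc(OC(C)=O)c(OC)c3)CC=C[C@@H]2c2ccc(OC)c(OC)c2)ccc1OC(C)=O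
F2 | step 4 | bis(tert-butyldimethylsilyl)curcumin | COc1cc(/C=C/C(O)=C/C(=O)/C=C/c2ccc(O[Si](C)(C)C(C)(C)C)c(OC)c2)ccc1O[Si](C)(C)C(C)(C)C
F3 | step 4 | silyl dienophile spiroborate of F2 with the VANOL diolate | CC(C)(C)[Si](C)(C)Oc1ccc(/C=C/C2=CC(/C=C/c3ccc(O[Si](C)(C)C(C)(C)C)c(OC)c3)=[O+][B-]3(O2)Oc2c(-c4c(O3)c5ccccc5cc4-c4ccccc4)c(-c4ccccc4)cc4ccccc24)cc1OC
F4 | step 4 | silyl cycloadduct spiroborate of F5 with the VANOL diolate | CC(C)(C)[Si](C)(C)Oc1ccc(/C=C/C2=CC([C@@H]3[C@@H](c4ccc(O[Si](C)(C)C(C)(C)C)c(OC)c4)CC=C[C@H]3c3ccc(OC)c(OC)c3)=[O+][B-]3(O2)Oc2c(-c4c(O3)c5ccccc5cc4-c4ccccc4)c(-c4ccccc4)cc4ccccc24)cc1OC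
F5 | step 4 | (1R,2R,6S)-bis(tert-butyldimethylsilyl) cycloadduct | COc1cc(/C=C/C(O)=C/C(=O)[C@@H]2[C@@H](c3ccc(O[Si](C)(C)C(C)(C)C)c(OC)c3)CC=C[C@H]2c2ccc(OC)c(OC)c2)ccc1O[Si](C)(C)C(C)(C)C
F6 | step 1 | racemic (E)-4-(3,4-dimethoxyphenyl)-1-(trimethylsilyl)but-3-en-2-ol | COc1ccc(/C=C/C(O)C[Si](C)(C)C)cc1OC
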